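The route rests on disconnecting ring B between the ketone carbon C8 and the alkylidene-bearing carbon C7 (eremophilane numbering). A nickel-catalysed alkylative cyclisation of an ynal with dimethylzinc forms this bond, closes ring B trans-fused onto a preformed ring A, and at the same time delivers the C13 methyl syn to C8. The tetrasubstituted C7=C11 alkene is thus formed with the geometry of the target (methyl cis to the carbonyl, hydroxymethyl cis to C6). The precursor is a monocyclic ring-A cyclohexane carrying a CH2CHO arm on C10 and a 4-silyloxybut-2-ynyl arm on quaternary C5. The C8 carbinol is then oxidised and C9 hydroxylated from the face opposite the angular methyl.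

Key step: step 11

Remark: atoms carry eremophilane numbers (ring A = C1–C5 and C10, ring B = C5–C10, C11–C13 = side chain on C7, C14 = methyl on C5, C15 = methyl on C4), and β is the face of the C14 methyl. The target is read as (3R,4R,5R,9S,10R): trans ring fusion (10α-H), 3α-ester, 4β-methyl, 9α-OH, (E)-C7=C11 with the C13 methyl cis to C8. PMB = 4-methoxybenzyl, TBS = tert-butyldimethylsilyl, TES = triethylsilyl. Compounds 1, 7, 23 and 25 are taken as commercially available.

Step 1
Reactants: 1 4-methoxy-3-methylphenol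
Product: 2 4,4-dimethoxy-3-methylcyclohexa-2,5-dien-1-one
Conditions: PhI(OAc)2, MeOH, 0 °C
Reagents that add atoms: methanol (CO)
Why: Oxidative dearomatisation of a para-methoxyphenol with a hypervalent iodine reagent in methanol should trap the phenoxenium ion at the methoxy-bearing carbon and give the quinone monoketal, with no stereocenter formed.

Step 2
Reactants: 2 4,4-dimethoxy-3-methylcyclohexa-2,5-dien-1-one
Product: 3 4,4-dimethoxy-3-methylcyclohex-2-en-1-one
Conditions: H2 (1 atm), RhCl(PPh3)3 (5 mol %), benzene/EtOH, rt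
Reagents that add atoms: none
Why: Chemoselective homogeneous hydrogenation with RhCl(PPh3)3 discriminates strongly by alkene substitution, so the disubstituted double bond of the cross-conjugated dienone should be saturated while the trisubstituted methyl-bearing enone bond survives, as in the reduction of 1,4-dien-3-ones to 4-en-3-ones.

Step 3
Reactants: 3 4,4-dimethoxy-3-methylcyclohex-2-en-1-one
Product: 4 (1R)-4,4-dimethoxy-3-methylcyclohex-2-en-1-ol
Conditions: (S)-2-methyl-CBS-oxazaborolidine (20 mol %), BH3·SMe2, THF, −20 °C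
Reagents that add atoms: none
Why: Corey–Bakshi–Shibata reduction in which the alkenyl flank acts as the large group, so the (S)-oxazaborolidine should deliver hydride to give the (R)-allylic alcohol, which becomes the C3 oxygen stereocenter and the source of all later stereocontrol.

Step 4
Reactants: 4 (1R)-4,4-dimethoxy-3-methylcyclohex-2-en-1-ol
Product: 5 1-({[(1R)-4,4-dimethoxy-3-methylcyclohex-2-en-1-yl]oxy}methyl)-4-methoxybenzene
Conditions: NaH, PMBCl, Bu4NI (cat.), THF/DMF, 0 °C → rt
Reagents that add atoms: 4-methoxybenzyl chloride (COc1ccc(CCl)cc1)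
Why: Williamson etherification under basic conditions leaves the acid-labile allylic ketal untouched and does not involve the stereocenter.

Step 5
Reactants: 5 1-({[(1R)-4,4-dimethoxy-3-methylcyclohex-2-en-1-yl]oxy}methyl)-4-methoxybenzene
Product: 6 (4R)-4-[(4-methoxybenzyl)oxy]-2-methylcyclohex-2-en-1-one
Conditions: oxalic acid (cat.), THF/H2O, rt
Reagents that add atoms: water (O)
Why: Mild acid-catalysed ketal hydrolysis should unveil the ketone next to the methyl-bearing alkene carbon, which transposes the functionality to the γ-alkoxy enone without touching the PMB ether or the stereocenter.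

Step 6
Reactants: 7 but-2-yne-1,4-diol
Product: 8 4-[(tert-butyldimethylsilyl)oxy]but-2-yn-1-ol
Conditions: NaH (1 equiv), THF, 0 °C; TBSCl
Reagents that add atoms: tert-butyldimethylsilyl chloride (CC(C)(C)[Si](C)(C)Cl)
Why: Monosilylation of a symmetrical diol through its sparingly soluble monosodium alkoxide should favour the mono-TBS ether (silyl ether formation).

Step 7
Reactants: 8 4-[(tert-butyldimethylsilyl)oxy]but-2-yn-1-ol
Product: 9 [(4-bromobut-2-yn-1-yl)oxy](tert-butyl)dimethylsilane
Conditions: CBr4, PPh3, CH2Cl2, 0 °C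
Reagents that add atoms: carbon tetrabromide (BrC(Br)(Br)Br)
Why: Appel bromination converts the primary propargylic alcohol into the bromide under neutral conditions that spare the silyl ether.

Step 8
Reactants: 6 (4R)-4-[(4-methoxybenzyl)oxy]-2-methylcyclohex-2-en-1-one; 9 [(4-bromobut-2-yn-1-yl)oxy](tert-butyl)dimethylsilane
Product: 11 (2R,3R,4R)-2-{4-[(tert-butyldimethylsilyl)oxy]but-2-yn-1-yl}-4-[(4-methoxybenzyl)oxy]-2,3-dimethylcyclohexan-1-one, via lithium enolate 10 (not isolated)
Conditions: Me2CuLi (from MeLi, CuI), Et2O, −78 → −30 °C; then 9, HMPA, THF, −30 °C → rt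
Reagents that add atoms: lithium dimethylcuprate ([Li+].C[Cu-]C)
Why: Tandem conjugate addition–enolate alkylation in which the cuprate should add anti to the γ-OPMB group (C4 methyl trans to the C3 oxygen) and the regiodefined tetrasubstituted enolate should be alkylated by the propargylic bromide on the face opposite the new C4 methyl, creating quaternary C5 with the two methyls cis.

Step 9
Reactants: 11 (2R,3R,4R)-2-{4-[(tert-butyldimethylsilyl)oxy]but-2-yn-1-yl}-4-[(4-methoxybenzyl)oxy]-2,3-dimethylcyclohexan-1-one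
Product: 12 C10-methylidene compound (11 with C=CH2 in place of C=O; 3α-OPMB, 4β-methyl, 5β-methyl, 5α-butynyl arm)
Conditions: Ph3PCH3Br, KOtBu, toluene, 80 °C
Reagents that add atoms: methyltriphenylphosphonium bromide (C[P+](c1ccccc1)(c1ccccc1)c1ccccc1.[Br-])
Why: Wittig methylenation with the unstabilised ylide at elevated temperature is the standard answer to a ketone flanked by a quaternary carbon, and no stereocenter can epimerise because C5 carries no hydrogen.

Step 10
Reactants: 12 C10-methylidene compound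
Product: 15 ynal (ring A with 10β-CH2CHO arm and 10α-H; 3α-OPMB; 4β-methyl; 5β-methyl; 5α-CH2C≡CCH2OTBS arm), via B-alkyl-9-BBN adduct 13 (not isolated), via lithium alkoxyaluminate adduct 14 (not isolated)
Conditions: 9-BBN, THF, rt; CO (1 atm), LiAlH(OtBu)3, THF, −30 → 0 °C; H2O2, pH 7 phosphate buffer, 0 °C
Reagents that add atoms: carbon monoxide ([C-]#[O+]); hydrogen peroxide (OO)
Why: Hydroboration–carbonylation (one-carbon homologation of an alkylborane to an aldehyde) in which 9-BBN should add to the 1,1-disubstituted alkene far faster than to the internal alkyne, boron going to the terminal carbon and hydrogen to C10 from the α face opposite the axial C14 methyl on the neighbouring C5, which sets C10 with the new arm equatorial and trans to the butynyl arm.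

Step 11
Reactants: 15 ynal
Product: 17 3α-[(4-methoxybenzyl)oxy]-12-[(tert-butyldimethylsilyl)oxy]eremophil-7(11)-en-8-ol (trans-decalin; 10α-H; 4β,5β-dimethyl; E alkene with the C13 methyl cis to C8; mixture of C8 epimers), via methylzinc alkoxide 16 (not isolated)
Conditions: Ni(cod)2 (10 mol %), Me2Zn (3 equiv), THF, 0 °C, slow addition of 15; aq. NH4Cl
Reagents that add atoms: dimethylzinc (C[Zn]C)
Why: Zerovalent nickel binds the aldehyde and the alkyne of 15 and undergoes oxidative cyclisation to an oxanickelacyclopentene, which forms the C8–C7 bond; transmetalation of methyl from zinc to nickel and C–C reductive elimination then place the methyl on C11 on the side of the former nickel, cis to C8, and release the zinc alkoxide 16. The closest known reaction type is the nickel-catalysed alkylative cyclisation of ynals with organozincs. Ring B closes in the 6-exo-dig mode and is trans-fused because the two arms are trans-diequatorial on the chair of ring A. The only new stereocenter, the C8 carbinol, is not controlled and need not be, since step 12 oxidises it; the element that matters, the geometry of the tetrasubstituted C7=C11 alkene, is fixed by the syn addition of C8 and methyl across the alkyne. The step needs alkylative coupling to win over direct addition of methylzinc to the aldehyde and over reductive cyclisation: methyl has no β-hydrogen, phosphine-free Ni(cod)2 favours the alkylative path, and slow addition of the ynal at 0 °C should keep the uncatalysed addition minor.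

Step 12
Reactants: 17 3α-[(4-methoxybenzyl)oxy]-12-[(tert-butyldimethylsilyl)oxy]eremophil-7(11)-en-8-ol
Product: 18 3α-[(4-methoxybenzyl)oxy]-12-[(tert-butyldimethylsilyl)oxy]eremophil-7(11)-en-8-one
Conditions: Dess–Martin periodinane, pyridine, CH2Cl2, 0 °C → rt
Reagents that add atoms: none
Why: Dess–Martin oxidation of the secondary allylic alcohol should give the enone under non-acidic, non-basic conditions that preserve the alkene geometry, and it removes the uncontrolled C8 stereocenter.

Step 13
Reactants: 18 3α-[(4-methoxybenzyl)oxy]-12-[(tert-butyldimethylsilyl)oxy]eremophil-7(11)-en-8-one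
Product: 20 9α-hydroxy-3α-[(4-methoxybenzyl)oxy]-12-[(tert-butyldimethylsilyl)oxy]eremophil-7(11)-en-8-one, via lithium dienolate 19 (not isolated)
Conditions: LiN(iPr)2, THF, −78 °C; then 2-(phenylsulfonyl)-3-phenyloxaziridine, −78 °C; aq. NH4Cl
Reagents that add atoms: 2-(phenylsulfonyl)-3-phenyloxaziridine (O=S(=O)(c1ccccc1)N1OC1c1ccccc1)
Why: Kinetic deprotonation of the enone at the α' carbon C9 and Davis oxidation of the cross-conjugated enolate should introduce oxygen from the α face, away from the axial C14 methyl that is 1,3-related to C9, giving the equatorial 9α-alcohol, which is also the more stable epimer.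

Step 14
Reactants: 20 9α-hydroxy-3α-[(4-methoxybenzyl)oxy]-12-[(tert-butyldimethylsilyl)oxy]eremophil-7(11)-en-8-one
Product: 21 3α-[(4-methoxybenzyl)oxy]-9α-[(triethylsilyl)oxy]-12-[(tert-butyldimethylsilyl)oxy]eremophil-7(11)-en-8-one
Conditions: Et3SiOTf, 2,6-lutidine, CH2Cl2, −78 °C
Reagents that add atoms: triethylsilyl trifluoromethanesulfonate (CC[Si](CC)(CC)OS(=O)(=O)C(F)(F)F)
Why: Silylation of the α-ketol with a silyl triflate and a hindered base masks the C9 hydroxyl so that only the C3 oxygen will be free for the later acylation.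

Step 15
Reactants: 21 3α-[(4-methoxybenzyl)oxy]-9α-[(triethylsilyl)oxy]-12-[(tert-butyldimethylsilyl)oxy]eremophil-7(11)-en-8-one
Product: 22 3α-hydroxy-9α-[(triethylsilyl)oxy]-12-[(tert-butyldimethylsilyl)oxy]eremophil-7(11)-en-8-one
Conditions: DDQ, CH2Cl2/pH 7 buffer, 0 °C
Reagents that add atoms: none
Why: Oxidative cleavage of the PMB ether with DDQ is orthogonal to both silyl ethers and to the electron-poor enone and should free the C3 alcohol alone.

Step 16
Reactants: 23 (E)-oct-2-enal
Product: 24 (E)-non-3-en-1-yne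
Conditions: LiN(iPr)2, TMSCHN2, THF, −78 °C; then 23, −78 °C → rt; aq. NH4Cl
Reagents that add atoms: (trimethylsilyl)diazomethane (C[Si](C)(C)C=[N+]=[N-])
Why: Colvin rearrangement, in which lithiated (trimethylsilyl)diazomethane adds to the aldehyde, Peterson elimination and loss of nitrogen give an alkylidene carbene and a 1,2-hydrogen shift gives the terminal alkyne, with the E alkene untouched and no methanol present that could add to the enal.

Step 17
Reactants: 24 (E)-non-3-en-1-yne; 25 ethyl (E)-3-iodoacrylate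
Product: 27 ethyl (2E,4E,6E)-5-methyldodeca-2,4,6-trienoate, via alkenylalane 26 (not isolated)
Conditions: Me3Al, Cp2ZrCl2 (25 mol %), (CH2Cl)2, rt; then 25, Pd(PPh3)4 (5 mol %), ZnCl2, THF, rt
Reagents that add atoms: trimethylaluminium (C[Al](C)C)
Why: Zirconium-catalysed methylalumination of the terminal alkyne is syn and places methyl on the internal carbon, and the Negishi coupling of the resulting alkenylalane with the E iodoacrylate proceeds with retention at both partners, so the trisubstituted 4E alkene and the all-E triene should result.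

Step 18
Reactants: 27 ethyl (2E,4E,6E)-5-methyldodeca-2,4,6-trienoate
Product: 28 (2E,4E,6E)-5-methyldodeca-2,4,6-trienoic acid
Conditions: LiOH, THF/MeOH/H2O, rt; then dilute HCl
Reagents that add atoms: lithium hydroxide ([Li+].[OH-])
Why: Saponification of the ethyl ester under mild conditions should leave the thermodynamically preferred all-E triene unchanged.

Step 19
Reactants: 22 3α-hydroxy-9α-[(triethylsilyl)oxy]-12-[(tert-butyldimethylsilyl)oxy]eremophil-7(11)-en-8-one; 28 (2E,4E,6E)-5-methyldodeca-2,4,6-trienoic acid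
Product: 30 9α-[(triethylsilyl)oxy]-12-[(tert-butyldimethylsilyl)oxy]-8-oxoeremophil-7(11)-en-3α-yl (2E,4E,6E)-5-methyldodeca-2,4,6-trienoate, via mixed anhydride 29 (not isolated)
Conditions: 2,4,6-Cl3C6H2COCl, Et3N, toluene, rt; then 22, DMAP, toluene, rt
Reagents that add atoms: none
Why: Yamaguchi esterification through the mixed anhydride and the acylpyridinium ion should acylate the equatorial secondary C3 alcohol, the only free hydroxyl, with retention at C3.

Step 20
Reactants: 30 9α-[(triethylsilyl)oxy]-12-[(tert-butyldimethylsilyl)oxy]-8-oxoeremophil-7(11)-en-3α-yl (2E,4E,6E)-5-methyldodeca-2,4,6-trienoate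
Product: 31 CNP0226738.2, (3R,4R,5R,9S,10R)-9,12-dihydroxy-8-oxoeremophil-7(11)-en-3-yl (2E,4E,6E)-5-methyldodeca-2,4,6-trienoate
Conditions: HF·pyridine, pyridine, THF, 0 °C → rt
Reagents that add atoms: none
Why: Buffered fluoride-mediated desilylation should remove the TES and TBS ethers without touching the trienoate ester, the α-ketol or the alkene geometry.

Compound list
1 | 4-methoxy-3-methylphenol | COc1ccc(O)cc1C | starting material
2 | 4,4-dimethoxy-3-methylcyclohexa-2,5-dien-1-one | COC1(OC)C=CC(=O)C=C1C | intermediate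
3 | 4,4-dimethoxy-3-methylcyclohex-2-en-1-one | COC1(OC)CCC(=O)C=C1C | intermediate
4 | (1R)-4,4-dimethoxy-3-methylcyclohex-2-en-1-ol | O[C@@H]1CCC(OC)(OC)C(C)=C1 | intermediate
5 | 1-({[(1R)-4,4-dimethoxy-3-methylcyclohex-2-en-1-yl]oxy}methyl)-4-methoxybenzene | COc1ccc(CO[C@@H]2CCC(OC)(OC)C(C)=C2)cc1 | intermediate
6 | (4R)-4-[(4-methoxybenzyl)oxy]-2-methylcyclohex-2-en-1-one | COc1ccc(CO[C@@H]2CCC(=O)C(C)=C2)cc1 | intermediate
7 | but-2-yne-1,4-diol | OCC#CCO | starting material
8 | 4-[(tert-butyldimethylsilyl)oxy]but-2-yn-1-ol | CC(C)(C)[Si](C)(C)OCC#CCO | intermediate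
9 | [(4-bromobut-2-yn-1-yl)oxy](tert-butyl)dimethylsilane | CC(C)(C)[Si](C)(C)OCC#CCBr | intermediate
10 | lithium (3R,4R)-4-[(4-methoxybenzyl)oxy]-2,3-dimethylcyclohex-1-en-1-olate (not isolated) | COc1ccc(CO[C@@H]2CCC(O[Li])=C(C)[C@H]2C)cc1 | intermediate
11 | (2R,3R,4R)-2-{4-[(tert-butyldimethylsilyl)oxy]but-2-yn-1-yl}-4-[(4-methoxybenzyl)oxy]-2,3-dimethylcyclohexan-1-one | COc1ccc(CO[C@@H]2CCC(=O)[C@](C)(CC#CCO[Si](C)(C)C(C)(C)C)[C@H]2C)cc1 | intermediate
12 | C10-methylidene compound (11 with C=CH2 in place of C=O; same configuration at C3, C4, C5) | COc1ccc(CO[C@@H]2CCC(=C)[C@](C)(CC#CCO[Si](C)(C)C(C)(C)C)[C@H]2C)cc1 | intermediate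
13 | B-alkyl-9-BBN adduct of 12 (boron on C9, 10α-H; not isolated) | COc1ccc(CO[C@@H]2CC[C@@H](CB3C4CCCC3CCC4)[C@](C)(CC#CCO[Si](C)(C)C(C)(C)C)[C@H]2C)cc1 | intermediate
14 | lithium tri-tert-butoxyaluminate of the α-boryl carbinol formed from 13, CO and hydride (not isolated) | [Li+].COc1ccc(CO[C@@H]2CC[C@@H](CC(O[Al-](OC(C)(C)C)(OC(C)(C)C)OC(C)(C)C)B3C4CCCC3CCC4)[C@](C)(CC#CCO[Si](C)(C)C(C)(C)C)[C@H]2C)cc1 | intermediate
15 | ynal: ring A with 10β-CH2CHO arm (10α-H), 3α-OPMB, 4β-methyl, 5β-methyl, 5α-(4-TBSO-but-2-ynyl) arm | COc1ccc(CO[C@@H]2CC[C@@H](CC=O)[C@](C)(CC#CCO[Si](C)(C)C(C)(C)C)[C@H]2C)cc1 | intermediate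
16 | methylzinc alkoxide of 17 (not isolated) | COc1ccc(CO[C@@H]2CC[C@H]3CC(O[Zn]C)/C(=C(\C)CO[Si](C)(C)C(C)(C)C)C[C@]3(C)[C@H]2C)cc1 | intermediate
17 | 3α-[(4-methoxybenzyl)oxy]-12-[(tert-butyldimethylsilyl)oxy]eremophil-7(11)-en-8-ol (trans-decalin, E alkene, C8 epimers) | COc1ccc(CO[C@@H]2CC[C@H]3CC(O)/C(=C(\C)CO[Si](C)(C)C(C)(C)C)C[C@]3(C)[C@H]2C)cc1 | intermediate
18 | 3α-[(4-methoxybenzyl)oxy]-12-[(tert-butyldimethylsilyl)oxy]eremophil-7(11)-en-8-one | COc1ccc(CO[C@@H]2CC[C@H]3CC(=O)/C(=C(\C)CO[Si](C)(C)C(C)(C)C)C[C@]3(C)[C@H]2C)cc1 | intermediate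
19 | lithium 8,9-dienolate of 18 (not isolated) | COc1ccc(CO[C@@H]2CC[C@H]3C=C(O[Li])/C(=C(\C)CO[Si](C)(C)C(C)(C)C)C[C@]3(C)[C@H]2C)cc1 | intermediate
20 | 9α-hydroxy-3α-[(4-methoxybenzyl)oxy]-12-[(tert-butyldimethylsilyl)oxy]eremophil-7(11)-en-8-one | COc1ccc(CO[C@@H]2CC[C@H]3[C@H](O)C(=O)/C(=C(\C)CO[Si](C)(C)C(C)(C)C)C[C@]3(C)[C@H]2C)cc1 | intermediate
21 | 3α-[(4-methoxybenzyl)oxy]-9α-[(triethylsilyl)oxy]-12-[(tert-butyldimethylsilyl)oxy]eremophil-7(11)-en-8-one | COc1ccc(CO[C@@H]2CC[C@H]3[C@H](O[Si](CC)(CC)CC)C(=O)/C(=C(\C)CO[Si](C)(C)C(C)(C)C)C[C@]3(C)[C@H]2C)cc1 | intermediate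
22 | 3α-hydroxy-9α-[(triethylsilyl)oxy]-12-[(tert-butyldimethylsilyl)oxy]eremophil-7(11)-en-8-one | O[C@@H]1CC[C@H]2[C@H](O[Si](CC)(CC)CC)C(=O)/C(=C(\C)CO[Si](C)(C)C(C)(C)C)C[C@]2(C)[C@H]1C | intermediate
23 | (E)-oct-2-enal | CCCCC/C=C/C=O | starting material
24 | (E)-non-3-en-1-yne | CCCCC/C=C/C#C | intermediate
25 | ethyl (E)-3-iodoacrylate | CCOC(=O)/C=C/I | starting material
26 | dimethyl[(1E,3E)-2-methylnona-1,3-dien-1-yl]alane (not isolated) | CCCCC/C=C/C(C)=C/[Al](C)C | intermediate
27 | ethyl (2E,4E,6E)-5-methyldodeca-2,4,6-trienoate | CCCCC/C=C/C(C)=C/C=C/C(=O)OCC | intermediate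
28 | (2E,4E,6E)-5-methyldodeca-2,4,6-trienoic acid | CCCCC/C=C/C(C)=C/C=C/C(=O)O | intermediate
29 | mixed anhydride of 28 with 2,4,6-trichlorobenzoic acid (not isolated) | CCCCC/C=C/C(C)=C/C=C/C(=O)OC(=O)c1c(Cl)cc(Cl)cc1Cl | intermediate
30 | 9α-[(triethylsilyl)oxy]-12-[(tert-butyldimethylsilyl)oxy]-8-oxoeremophil-7(11)-en-3α-yl (2E,4E,6E)-5-methyldodeca-2,4,6-trienoate | CCCCC/C=C/C(C)=C/C=C/C(=O)O[C@@H]1CC[C@H]2[C@H](O[Si](CC)(CC)CC)C(=O)/C(=C(\C)CO[Si](C)(C)C(C)(C)C)C[C@]2(C)[C@H]1C | intermediate
31 | CNP0226738.2, (3R,4R,5R,9S,10R)-9,12-dihydroxy-8-oxoeremophil-7(11)-en-3-yl (2E,4E,6E)-5-methyldodeca-2,4,6-trienoate | CCCCC/C=C/C(C)=C/C=C/C(=O)O[C@@H]1CC[C@H]2[C@H](O)C(=O)/C(=C(\C)CO)C[C@]2(C)[C@H]1C | target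

Total step count: 20. Longest linear sequence: 15 steps (steps 1–5, 8–15, 19 and 20); steps 6–7 and 16–18 are side branches.

Steps most likely to fail

Step 11 (key step). What may go wrong: uncatalysed transfer of methyl from zinc to the aldehyde may outrun the oxidative cyclisation, or the six-membered oxanickelacycle may form so slowly that the ynal oligomerises. The fallback sets out from 15 and comes back at 18, so step 12 is then not needed. Chlorite oxidation (NaClO2, NaH2PO4, 2-methylbut-2-ene, tBuOH/H2O) should give the carboxylic acid F1, and TMSCHN2 in MeOH/toluene its methyl ester F2. Treatment with Ti(OiPr)4 and two equivalents of iPrMgCl (Et2O, −50 → 0 °C) should turn the alkyne into a divalent titanium alkyne complex, whose tether-side carbon attacks the ester in an intramolecular nucleophilic acyl substitution. This closes ring B through the same C8–C7 bond and leaves a vinyl–titanium bond on C11 syn to C8. Iodine should then give the (Z)-β-iodo enone F3, and a Negishi coupling (MeZnCl, Pd(PPh3)4, THF), which proceeds with retention, should deliver 18.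

Step 10. What may go wrong: incomplete uptake of carbon monoxide by the hindered alkylborane, over-reduction of the acylborane, or competing hydroboration of the alkyne. The fallback sets out from 12 and comes back at 15. Hydroboration with 9-BBN and oxidation with NaOH/H2O2 should give the primary alcohol F4, and Dess–Martin oxidation the aldehyde F5. A Wittig reaction with Ph3P=CHOMe (from Ph3PCH2OMe chloride and KN(SiMe3)2, THF, −78 → 0 °C, kept cold to avoid epimerisation at C10) should give the enol ether F6. Hydrolysis with dilute HCl in THF should then give 15.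

Step 13. What may go wrong: loss of regiocontrol in the deprotonation (removal of a γ proton at C12 or C13, which gives the extended dienolate and scrambles the geometry of the C7=C11 bond), or attack of the oxidant from the β face. The fallback sets out from 18 and comes back at 20. α'-Acetoxylation with Mn(OAc)3·2H2O in refluxing benzene (enolate of trivalent manganese, acetate transfer to C9, equatorial product expected) should give the acetate F7. Brief methanolysis (K2CO3, MeOH, 0 °C) should then give 20.

Further compounds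
F1 | step 11 | carboxylic acid from 15 (CH2CO2H arm on C10) | COc1ccc(CO[C@@H]2CC[C@@H](CC(=O)O)[C@](C)(CC#CCO[Si](C)(C)C(C)(C)C)[C@H]2C)cc1
F2 | step 11 | methyl ester of F1 | COc1ccc(CO[C@@H]2CC[C@@H](CC(=O)OC)[C@](C)(CC#CCO[Si](C)(C)C(C)(C)C)[C@H]2C)cc1
F3 | step 11 | (Z)-11-iodo-13-nor analogue of 18 (iodine on C11 cis to C8) | COc1ccc(CO[C@@H]2CC[C@H]3CC(=O)/C(=C(\I)CO[Si](C)(C)C(C)(C)C)C[C@]3(C)[C@H]2C)cc1
F4 | step 10 | primary alcohol from 12 (10β-CH2OH, 10α-H) | COc1ccc(CO[C@@H]2CC[C@@H](CO)[C@](C)(CC#CCO[Si](C)(C)C(C)(C)C)[C@H]2C)cc1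
F5 | step 10 | aldehyde from F4 (10β-CHO) | COc1ccc(CO[C@@H]2CC[C@@H](C=O)[C@](C)(CC#CCO[Si](C)(C)C(C)(C)C)[C@H]2C)cc1
F6 | step 10 | methyl enol ether from F5 (E/Z mixture) | COc1ccc(CO[C@@H]2CC[C@@H](C=COC)[C@](C)(CC#CCO[Si](C)(C)C(C)(C)C)[C@H]2C)cc1
F7 | step 13 | 9α-acetoxy derivative of 18 | COc1ccc(CO[C@@H]2CC[C@H]3[C@H](OC(C)=O)C(=O)/C(=C(\C)CO[Si](C)(C)C(C)(C)C)C[C@]3(C)[C@H]2C)cc1
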